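The decalin is opened at C9–C10 and C4–C5, so that the chain C9–C10–C5–C4 is stitched into both rings by one cation–olefin cascade. Ionising a tertiary chloride at C9 lets the cation add to C10 of a (Z)-C5=C10 olefin (ring B) and a propargylsilane capture C5 through C4 (ring A). The Z geometry becomes the cis ring fusion, the single C8 methyl stereocentre steers C9, C10 and C5, and the alkyne terminus becomes the exocyclic carbon on C4. The precursor is an open-chain chloride carrying C8, the Z olefin, the propargylsilane and the arene, whose phenol is masked as a pivalate so that neither oxygen nor ring can trap the cation.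

Key step: step 15

Remark on numbering and assumptions: terpenoid numbering is used (ring A = C1–C5 and C10, ring B = C5–C10; C4 bears the exocyclic carbon, C8 the secondary methyl, C9 the arylmethyl group). Chloride 22 is assumed to be usable as its mixture of C9 epimers, because both ionise to the same planar cation.

Step 1
Reactants: 1 hex-5-yn-1-ol; 2 (iodomethyl)trimethylsilane
Product: 4 7-(trimethylsilyl)hept-5-yn-1-ol, via dilithiated hex-5-yn-1-ol 3 (not isolated)
Conditions: n-BuLi (2.1 equiv), THF, −78 to 0 °C; then 2, reflux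
Reagents that add atoms: none
Why: the lithium acetylide of the dianion is far more nucleophilic towards the primary iodide than the aggregated lithium alkoxide, so acetylide SN2 alkylation should install the propargylsilane without protection of the hydroxyl group.

Step 2
Reactants: 4 7-(trimethylsilyl)hept-5-yn-1-ol
Product: 5 7-(trimethylsilyl)hept-5-ynal
Conditions: Dess–Martin periodinane, CH2Cl2, 0 °C to rt
Reagents that add atoms: none
Why: Dess–Martin oxidation of a primary alcohol stops at the aldehyde under near-neutral conditions that leave the propargylsilane untouched.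

Step 3
Reactants: 5 7-(trimethylsilyl)hept-5-ynal
Product: 6 [(7Z)-8-iodonon-7-en-2-yn-1-yl]trimethylsilane
Conditions: EtPPh3I, n-BuLi, THF, 0 °C; I2, −78 °C; NaN(SiMe3)2, −20 °C; then 5, −78 to −20 °C
Reagents that add atoms: ethyltriphenylphosphonium iodide, CC[P+](c1ccccc1)(c1ccccc1)c1ccccc1.[I-]; iodine, II
Why: the α-iodo Wittig reaction (Stork–Zhao olefination with Ph3P=C(I)CH3) of an unhindered aliphatic aldehyde is kinetically Z-selective, which places iodine cis to the chain and fixes the future C5=C10 geometry at a stage where isomers can still be separated.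

Step 4
Reactants: 7 methyl (2R)-3-hydroxy-2-methylpropanoate
Product: 8 methyl (2R)-3-{[tert-butyl(dimethyl)silyl]oxy}-2-methylpropanoate
Conditions: t-BuMe2SiCl, imidazole, CH2Cl2, rt
Reagents that add atoms: tert-butyl(chloro)dimethylsilane, CC(C)(C)[Si](C)(C)Cl
Why: imidazole-mediated silylation of the primary alcohol is chemoselective and does not touch the α-stereocentre, which becomes C8.

Step 5
Reactants: 8 methyl (2R)-3-{[tert-butyl(dimethyl)silyl]oxy}-2-methylpropanoate
Product: 9 (2R)-3-{[tert-butyl(dimethyl)silyl]oxy}-2-methylpropanal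
Conditions: i-Bu2AlH (1.1 equiv), CH2Cl2, −78 °C; aq. potassium sodium tartrate; used at once
Reagents that add atoms: none
Why: partial reduction of an ester by i-Bu2AlH at −78 °C stops at the aldehyde oxidation level and the cold, non-basic conditions preserve the α-stereocentre.

Step 6
Reactants: 9 (2R)-3-{[tert-butyl(dimethyl)silyl]oxy}-2-methylpropanal
Product: 10 tert-butyl(dimethyl){[(2S)-2-methylbut-3-en-1-yl]oxy}silane
Conditions: Ph3PCH3Br, KN(SiMe3)2, THF, −78 to 0 °C
Reagents that add atoms: methyltriphenylphosphonium bromide, C[P+](c1ccccc1)(c1ccccc1)c1ccccc1.[Br-]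
Why: Wittig methylenation with salt-free Ph3P=CH2 at low temperature converts the α-chiral aldehyde into the terminal alkene faster than it enolises, so the stereocentre is retained (the descriptor changes to S only through the priority rules).

Step 7
Reactants: 10 tert-butyl(dimethyl){[(2S)-2-methylbut-3-en-1-yl]oxy}silane; 6 [(7Z)-8-iodonon-7-en-2-yn-1-yl]trimethylsilane
Product: 12 tert-butyl{[(2S,5Z)-2,5-dimethyl-12-(trimethylsilyl)dodec-5-en-10-yn-1-yl]oxy}dimethylsilane, via B-alkyl-9-borabicyclononane 11 (not isolated)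
Conditions: 10 (1.3 equiv), 9-BBN (1.25 equiv), THF, rt; then 6, PdCl2(dppf), AsPh3, Cs2CO3, DMF/H2O, rt
Reagents that add atoms: none
Why: 9-BBN hydroborates the terminal alkene at its CH2 terminus and the B-alkyl Suzuki–Miyaura coupling with the vinyl iodide proceeds with retention of olefin geometry, which joins C5 to C6 and delivers the (Z)-trisubstituted olefin.

Step 8
Reactants: 12 tert-butyl{[(2S,5Z)-2,5-dimethyl-12-(trimethylsilyl)dodec-5-en-10-yn-1-yl]oxy}dimethylsilane
Product: 13 (2S,5Z)-2,5-dimethyl-12-(trimethylsilyl)dodec-5-en-10-yn-1-ol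
Conditions: camphorsulfonic acid (10 mol %), MeOH/CH2Cl2, 0 °C
Reagents that add atoms: none
Why: acid-catalysed methanolysis cleaves a primary silyl ether under conditions too mild to protonate the olefin or the propargylsilane.

Step 9
Reactants: 13 (2S,5Z)-2,5-dimethyl-12-(trimethylsilyl)dodec-5-en-10-yn-1-ol
Product: 14 (2S,5Z)-2,5-dimethyl-12-(trimethylsilyl)dodec-5-en-10-ynoic acid
Conditions: TEMPO (20 mol %), PhI(OAc)2 (2.2 equiv), MeCN/H2O, rt
Reagents that add atoms: water, O
Why: the TEMPO/PhI(OAc)2 oxidation in wet acetonitrile takes the primary alcohol through the aldehyde hydrate to the acid without electrophilic halogen or strong acid, so the olefin, the propargylsilane and the α-stereocentre are preserved.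

Step 10
Reactants: 15 methyl 4-hydroxy-3-methylbenzoate
Product: 16 methyl 4-[(2,2-dimethylpropanoyl)oxy]-3-methylbenzoate
Conditions: t-BuCOCl, Et3N, DMAP (cat.), CH2Cl2, 0 °C to rt
Reagents that add atoms: pivaloyl chloride, CC(C)(C)C(Cl)=O
Why: DMAP-catalysed acylation of the phenol gives a hindered aryl ester that is inert to the later organometallic steps and makes the oxygen non-nucleophilic.

Step 11
Reactants: 16 methyl 4-[(2,2-dimethylpropanoyl)oxy]-3-methylbenzoate
Product: 17 methyl 3-(bromomethyl)-4-[(2,2-dimethylpropanoyl)oxy]benzoate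
Conditions: N-bromosuccinimide, AIBN (cat.), PhCF3, 85 °C
Reagents that add atoms: N-bromosuccinimide, O=C1CCC(=O)N1Br
Why: Wohl–Ziegler bromination under radical conditions selects the benzylic methyl group, since the ester and the acyloxy group deactivate the ring towards electrophilic bromination.

Step 12
Reactants: 14 (2S,5Z)-2,5-dimethyl-12-(trimethylsilyl)dodec-5-en-10-ynoic acid; 17 methyl 3-(bromomethyl)-4-[(2,2-dimethylpropanoyl)oxy]benzoate
Product: 20 methyl 3-[(3S,6Z)-3,6-dimethyl-2-oxo-13-(trimethylsilyl)tridec-6-en-11-yn-1-yl]-4-[(2,2-dimethylpropanoyl)oxy]benzoate, via acid chloride 18 (not isolated), via arylmethylzinc bromide 19 (not isolated)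
Conditions: 14, 1-chloro-N,N,2-trimethylprop-1-en-1-amine, CH2Cl2, 0 °C; 17, Zn dust, LiCl, THF, 0 °C; then Pd(PPh3)4 (5 mol %), THF, 0 °C to rt
Reagents that add atoms: none
Why: the Ghosez reagent makes the acid chloride without HCl that could attack the olefin or the propargylsilane, and the palladium-catalysed Negishi acylation with the ester-tolerant benzylic zinc reagent gives the ketone without epimerising the α-stereocentre.

Step 13
Reactants: 20 methyl 3-[(3S,6Z)-3,6-dimethyl-2-oxo-13-(trimethylsilyl)tridec-6-en-11-yn-1-yl]-4-[(2,2-dimethylpropanoyl)oxy]benzoate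
Product: 21 methyl 4-[(2,2-dimethylpropanoyl)oxy]-3-[(3S,6Z)-2-hydroxy-2,3,6-trimethyl-13-(trimethylsilyl)tridec-6-en-11-yn-1-yl]benzoate (both C2 epimers)
Conditions: MeLi, CeCl3, THF, −78 °C; AcOH quench at −78 °C
Reagents that add atoms: methyllithium, [Li]C
Why: the weakly basic organocerium reagent adds to the enolisable benzyl ketone at −78 °C much faster than to either ester (organocerium 1,2-addition), and the new carbinol centre may form as either epimer because C9 is ionised later.

Step 14
Reactants: 21 methyl 4-[(2,2-dimethylpropanoyl)oxy]-3-[(3S,6Z)-2-hydroxy-2,3,6-trimethyl-13-(trimethylsilyl)tridec-6-en-11-yn-1-yl]benzoate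
Product: 22 methyl 3-[(3S,6Z)-2-chloro-2,3,6-trimethyl-13-(trimethylsilyl)tridec-6-en-11-yn-1-yl]-4-[(2,2-dimethylpropanoyl)oxy]benzoate (both C2 epimers)
Conditions: 1-chloro-N,N,2-trimethylprop-1-en-1-amine (1.5 equiv), CH2Cl2, −20 to 0 °C; pentane, rapid filtration; used at once
Reagents that add atoms: 1-chloro-N,N,2-trimethylprop-1-en-1-amine, CC(C)=C(Cl)N(C)C
Why: the α-chloroenamine converts the tertiary alcohol into an alkoxyiminium chloride that collapses within the ion pair to the tertiary chloride (Ghosez chlorination) under neutral, HCl-free conditions at low temperature, so the olefin and the propargylsilane should not be engaged.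

Step 15
Reactants: 22 methyl 3-[(3S,6Z)-2-chloro-2,3,6-trimethyl-13-(trimethylsilyl)tridec-6-en-11-yn-1-yl]-4-[(2,2-dimethylpropanoyl)oxy]benzoate
Product: 26 methyl 4-[(2,2-dimethylpropanoyl)oxy]-3-{[(1R,2S,4aS,8aR)-5-ethenylidene-1,2,4a-trimethyldecahydronaphthalen-1-yl]methyl}benzoate, via C9 tertiary cation 23 (not isolated), via ring B C5 cation 24 (not isolated), via exocyclic vinyl cation 25 (not isolated)
Conditions: SnCl4 (3.5 equiv), 2,6-di-tert-butyl-4-methylpyridine (2 equiv), CH2Cl2, −78 °C; aq. NaHCO3
Reagents that add atoms: none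
Why: Proposed new method: SnCl4 abstracts chloride from either C9 epimer of 22 to give the planar tertiary cation 23, the (Z)-C5=C10 olefin attacks it through C10 (ring B, 6-endo-trig) to give the C5 cation 24, the propargylsilane adds through C4 (ring A, 6-exo-dig) and the β-silyl vinyl cation 25 loses Me3SiCl to leave the allene; the closest known reaction types are cation–olefin polycyclisations terminated by propargylsilanes and Lewis-acid ionisation of tertiary chlorides buffered by a hindered pyridine. C9 and C10 are set in a chair transition state for ring B in which the C8 methyl (the only stereocentre present) and the arylmethyl group are equatorial, so the C9 methyl becomes axial and cis to the C8 methyl. The Z geometry places C1 axial and H10 equatorial on that chair, and anti addition across the olefin (C4 enters C5 opposite to the new C9–C10 bond) then gives the cis ring fusion with the C5 methyl and H10 on the same face. The step needs one facial sense of chair folding and capture of 24 before it relaxes; the first should be secured by the equatorial preference at C8, the second by the tethered, strongly nucleophilic propargylsilane. The pivalate and the ester keep the aryl oxygen and the ring from trapping 23 (dihydrobenzofuran or Friedel–Crafts closure), and the hindered pyridine removes protons that would cause protodesilylation or elimination.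

Step 16
Reactants: 26 methyl 4-[(2,2-dimethylpropanoyl)oxy]-3-{[(1R,2S,4aS,8aR)-5-ethenylidene-1,2,4a-trimethyldecahydronaphthalen-1-yl]methyl}benzoate
Product: 27 methyl 4-[(2,2-dimethylpropanoyl)oxy]-3-{[(1R,2S,4aS,8aR)-1,2,4a-trimethyl-5-oxodecahydronaphthalen-1-yl]methyl}benzoate
Conditions: O3, CH2Cl2/MeOH, −78 °C; then Me2S, −78 °C to rt
Reagents that add atoms: ozone, [O-][O+]=O
Why: ozonolysis cleaves both cumulated double bonds of the allene and reductive work-up leaves the C4 ketone, while the electron-poor arene and the esters are inert to ozone at −78 °C.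

Step 17
Reactants: 27 methyl 4-[(2,2-dimethylpropanoyl)oxy]-3-{[(1R,2S,4aS,8aR)-1,2,4a-trimethyl-5-oxodecahydronaphthalen-1-yl]methyl}benzoate
Product: 28 methyl 4-hydroxy-3-{[(1R,2S,4aS,8aR)-1,2,4a-trimethyl-5-oxodecahydronaphthalen-1-yl]methyl}benzoate
Conditions: K2CO3 (1.5 equiv), MeOH, rt; aq. NH4Cl
Reagents that add atoms: none
Why: base-mediated methanolysis (transesterification) removes the activated aryl pivalate while the methyl benzoate is simply regenerated and no stereocentre is α to the ketone.

Step 18
Reactants: 28 methyl 4-hydroxy-3-{[(1R,2S,4aS,8aR)-1,2,4a-trimethyl-5-oxodecahydronaphthalen-1-yl]methyl}benzoate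
Product: 29 methyl 4-hydroxy-3-{[(1R,2S,4aS,8aR)-1,2,4a-trimethyl-5-methylidenedecahydronaphthalen-1-yl]methyl}benzoate
Conditions: Ph3PCH3Br (4 equiv), KN(SiMe3)2 (3.8 equiv), toluene, 0 to 80 °C; aq. NH4Cl
Reagents that add atoms: methyltriphenylphosphonium bromide, C[P+](c1ccccc1)(c1ccccc1)c1ccccc1.[Br-]
Why: Wittig methylenation with excess Ph3P=CH2 at elevated temperature converts the hindered C4 ketone into the exocyclic methylene, the phenoxide formed in the flask deactivating the para ester towards the ylide, and no stereocentre can epimerise.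

Compound list
1 | hex-5-yn-1-ol | C#CCCCCO | starting material
2 | (iodomethyl)trimethylsilane | C[Si](C)(C)CI | starting material
3 | dilithiated hex-5-yn-1-ol (lithium 6-lithiohex-5-yn-1-olate) | [Li]C#CCCCCO[Li] | intermediate (not isolated)
4 | 7-(trimethylsilyl)hept-5-yn-1-ol | C[Si](C)(C)CC#CCCCCO | intermediate
5 | 7-(trimethylsilyl)hept-5-ynal | C[Si](C)(C)CC#CCCCC=O | intermediate
6 | [(7Z)-8-iodonon-7-en-2-yn-1-yl]trimethylsilane | C[Si](C)(C)CC#CCCC/C=C(/C)I | intermediate
7 | methyl (2R)-3-hydroxy-2-methylpropanoate | COC(=O)[C@H](C)CO | starting material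
8 | methyl (2R)-3-{[tert-butyl(dimethyl)silyl]oxy}-2-methylpropanoate | COC(=O)[C@H](C)CO[Si](C)(C)C(C)(C)C | intermediate
9 | (2R)-3-{[tert-butyl(dimethyl)silyl]oxy}-2-methylpropanal | O=C[C@H](C)CO[Si](C)(C)C(C)(C)C | intermediate
10 | tert-butyl(dimethyl){[(2S)-2-methylbut-3-en-1-yl]oxy}silane | C=C[C@H](C)CO[Si](C)(C)C(C)(C)C | intermediate
11 | 9-[(3S)-4-{[tert-butyl(dimethyl)silyl]oxy}-3-methylbutyl]-9-borabicyclo[3.3.1]nonane | CC(C)(C)[Si](C)(C)OC[C@@H](C)CCB1C2CCCC1CCC2 | intermediate (not isolated)
12 | tert-butyl{[(2S,5Z)-2,5-dimethyl-12-(trimethylsilyl)dodec-5-en-10-yn-1-yl]oxy}dimethylsilane | C[Si](C)(C)CC#CCCC/C=C(/C)CC[C@H](C)CO[Si](C)(C)C(C)(C)C | intermediate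
13 | (2S,5Z)-2,5-dimethyl-12-(trimethylsilyl)dodec-5-en-10-yn-1-ol | C[Si](C)(C)CC#CCCC/C=C(/C)CC[C@H](C)CO | intermediate
14 | (2S,5Z)-2,5-dimethyl-12-(trimethylsilyl)dodec-5-en-10-ynoic acid | C[Si](C)(C)CC#CCCC/C=C(/C)CC[C@H](C)C(=O)O | intermediate
15 | methyl 4-hydroxy-3-methylbenzoate | COC(=O)c1ccc(O)c(C)c1 | starting material
16 | methyl 4-[(2,2-dimethylpropanoyl)oxy]-3-methylbenzoate | COC(=O)c1ccc(OC(=O)C(C)(C)C)c(C)c1 | intermediate
17 | methyl 3-(bromomethyl)-4-[(2,2-dimethylpropanoyl)oxy]benzoate | COC(=O)c1ccc(OC(=O)C(C)(C)C)c(CBr)c1 | intermediate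
18 | (2S,5Z)-2,5-dimethyl-12-(trimethylsilyl)dodec-5-en-10-ynoyl chloride | C[Si](C)(C)CC#CCCC/C=C(/C)CC[C@H](C)C(Cl)=O | intermediate (not isolated)
19 | bromo{[5-(methoxycarbonyl)-2-(pivaloyloxy)phenyl]methyl}zinc | COC(=O)c1ccc(OC(=O)C(C)(C)C)c(C[Zn]Br)c1 | intermediate (not isolated)
20 | methyl 3-[(3S,6Z)-3,6-dimethyl-2-oxo-13-(trimethylsilyl)tridec-6-en-11-yn-1-yl]-4-[(2,2-dimethylpropanoyl)oxy]benzoate | C[Si](C)(C)CC#CCCC/C=C(/C)CC[C@H](C)C(=O)Cc1cc(C(=O)OC)ccc1OC(=O)C(C)(C)C | intermediate
21 | methyl 4-[(2,2-dimethylpropanoyl)oxy]-3-[(3S,6Z)-2-hydroxy-2,3,6-trimethyl-13-(trimethylsilyl)tridec-6-en-11-yn-1-yl]benzoate (both C2 epimers) | C[Si](C)(C)CC#CCCC/C=C(/C)CC[C@H](C)C(C)(O)Cc1cc(C(=O)OC)ccc1OC(=O)C(C)(C)C | intermediate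
22 | methyl 3-[(3S,6Z)-2-chloro-2,3,6-trimethyl-13-(trimethylsilyl)tridec-6-en-11-yn-1-yl]-4-[(2,2-dimethylpropanoyl)oxy]benzoate (both C2 epimers; key-step precursor) | C[Si](C)(C)CC#CCCC/C=C(/C)CC[C@H](C)C(C)(Cl)Cc1cc(C(=O)OC)ccc1OC(=O)C(C)(C)C | intermediate
23 | C9 tertiary cation from 22 | C[Si](C)(C)CC#CCCC/C=C(/C)CC[C@H](C)[C+](C)Cc1cc(C(=O)OC)ccc1OC(=O)C(C)(C)C | intermediate (not isolated)
24 | ring B closed, cation at C5 | C[Si](C)(C)CC#CCCC[C@@H]1[C@](C)(Cc2cc(C(=O)OC)ccc2OC(=O)C(C)(C)C)[C@@H](C)CC[C+]1C | intermediate (not isolated)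
25 | bicyclic exocyclic β-silyl vinyl cation | C[Si](C)(C)C[C+]=C1CCC[C@@H]2[C@](C)(Cc3cc(C(=O)OC)ccc3OC(=O)C(C)(C)C)[C@@H](C)CC[C@]12C | intermediate (not isolated)
26 | methyl 4-[(2,2-dimethylpropanoyl)oxy]-3-{[(1R,2S,4aS,8aR)-5-ethenylidene-1,2,4a-trimethyldecahydronaphthalen-1-yl]methyl}benzoate (key-step product) | C=C=C1CCC[C@@H]2[C@](C)(Cc3cc(C(=O)OC)ccc3OC(=O)C(C)(C)C)[C@@H](C)CC[C@]12C | intermediate
27 | methyl 4-[(2,2-dimethylpropanoyl)oxy]-3-{[(1R,2S,4aS,8aR)-1,2,4a-trimethyl-5-oxodecahydronaphthalen-1-yl]methyl}benzoate | O=C1CCC[C@@H]2[C@](C)(Cc3cc(C(=O)OC)ccc3OC(=O)C(C)(C)C)[C@@H](C)CC[C@]12C | intermediate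
28 | methyl 4-hydroxy-3-{[(1R,2S,4aS,8aR)-1,2,4a-trimethyl-5-oxodecahydronaphthalen-1-yl]methyl}benzoate | O=C1CCC[C@@H]2[C@](C)(Cc3cc(C(=O)OC)ccc3O)[C@@H](C)CC[C@]12C | intermediate
29 | methyl 4-hydroxy-3-{[(1R,2S,4aS,8aR)-1,2,4a-trimethyl-5-methylidenedecahydronaphthalen-1-yl]methyl}benzoate | C=C1CCC[C@@H]2[C@](C)(Cc3cc(C(=O)OC)ccc3O)[C@@H](C)CC[C@]12C | target

Total step count: 18.
Longest linear sequence: 13 steps (steps 1, 2, 3, 7, 8, 9, 12, 13, 14, 15, 16, 17, 18 from 1; the branch from 7 through steps 4, 5, 6 is equally long).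

Steps most likely to fail

Step 15 (bears the new-method label).
- What may go wrong: cation 23 may lose a proton or suffer a 1,2-hydride shift from C8 before ring B closes. The chair may fold with the other facial sense. Cation 24 may relax before capture, so that the Z-olefin information and the cis fusion are eroded.
- Fallback (known reaction types), sets out from 20 and returns at 26: ketone 20 is methylenated with the non-basic Takai–Lombardo reagent (Zn, CH2Br2, TiCl4), which does not epimerise C8 and tolerates both esters, to give the C9 methylidene alkene F1. F1 is then cyclised by cobalt-hydride hydrogen-atom transfer with radical–polar crossover (Co(salen), C16H14CoN2O2, an N-fluoropyridinium oxidant, a silane, hexafluoroisopropanol). This is an established way to start polyene bicyclisations at a 1,1-disubstituted alkene while trisubstituted olefins are left alone. Hydrogen is delivered to the terminal CH2, the C9 cation arises without Lewis acid or leaving group, and ring closure with propargylsilane termination should then lead to 26.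

Step 14.
- What may go wrong: ionisation during chlorination may end in elimination towards the conjugated styrene or in premature, uncontrolled cyclisation, and the chloride may decompose on isolation.
- Fallback, sets out from 21 and returns at 26: 21 is O-acylated with trifluoroacetic anhydride and 2,6-di-tert-butyl-4-methylpyridine in CH2Cl2 at −40 °C, which does not break the C9–O bond, to give the tertiary trifluoroacetate F2. F2 is not isolated but ionised in the same flask with SnCl4 at −78 °C, so that the cation is generated only under the conditions of the bicyclisation.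

Step 18.
- What may go wrong: addition of the ylide to the ketone flanked by the quaternary C5 may be too slow, with competing attack at the ester or decomposition on prolonged heating.
- Fallback, sets out from 27 and returns at 29: 27 is methylenated with the ester-tolerant Takai–Lombardo reagent (Zn, CH2Br2, TiCl4) to give the methylidene pivalate F3. Methanolysis of F3 (K2CO3, MeOH, rt) then gives 29.

Further compounds
F1 | step 15 | methyl 3-[(3S,6Z)-3,6-dimethyl-2-methylidene-13-(trimethylsilyl)tridec-6-en-11-yn-1-yl]-4-[(2,2-dimethylpropanoyl)oxy]benzoate | C[Si](C)(C)CC#CCCC/C=C(/C)CC[C@H](C)C(=C)Cc1cc(C(=O)OC)ccc1OC(=O)C(C)(C)C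
F2 | step 14 | methyl 4-[(2,2-dimethylpropanoyl)oxy]-3-[(3S,6Z)-2,3,6-trimethyl-2-(trifluoroacetoxy)-13-(trimethylsilyl)tridec-6-en-11-yn-1-yl]benzoate (both C2 epimers) | C[Si](C)(C)CC#CCCC/C=C(/C)CC[C@H](C)C(C)(OC(=O)C(F)(F)F)Cc1cc(C(=O)OC)ccc1OC(=O)C(C)(C)C
F3 | step 18 | methyl 4-[(2,2-dimethylpropanoyl)oxy]-3-{[(1R,2S,4aS,8aR)-1,2,4a-trimethyl-5-methylidenedecahydronaphthalen-1-yl]methyl}benzoate | C=C1CCC[C@@H]2[C@](C)(Cc3cc(C(=O)OC)ccc3OC(=O)C(C)(C)C)[C@@H](C)CC[C@]12C
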